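**Retrosynthetic overview**

1. Oleiferinone 23 ⇒ isoxazole 20: the 2-acyl-1,3-dione is carried as a 4-acylisoxazole and unmasked by N–O hydrogenolysis, hydrolysis and desilylation.
2. 20 ⇒ nitrile oxide 18 + dione 16 by 1,3-dipolar cycloaddition, which forms the isoxazole ring and the C2–acyl C–C bond and joins the two halves.
3. 18 ⇐ oxime 7 ⇐ alcohol 5 ⇐ 11-bromoundecan-1-ol 1 + 2-phenylethylmagnesium chloride 2 (copper-catalysed sp3–sp3 coupling).
4. 16 ⇐ intramolecular Claisen closure of keto ester 13 ⇐ (S)-5-oxotetrahydrofuran-2-carboxylic acid 8, which carries the only stereocentre (it is the nitrous-acid deamination product of L-glutamic acid).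
5. Ring order: the six-membered carbocycle first (step 6), then the isoxazole (step 7), which is opened again in step 8.

Assumption: the target stereocentre is (S) as read from the SMILES; 8 and 2 (THF solution) are bought.

**Route**

Step 1
Reactants: 1 11-bromoundecan-1-ol; 2 2-phenylethylmagnesium chloride
Product: 5 13-phenyltridecan-1-ol, via chloromagnesium 11-bromoundecan-1-olate 3 (not isolated), via chloromagnesium 13-phenyltridecan-1-olate 4 (not isolated)
Conditions: 2 (2.3 equiv), Li2CuCl4 (3 mol %), THF, −10 °C → rt; 1 M HCl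
Reagents that add atoms: none
Why: Kochi-type copper-catalysed sp3–sp3 cross-coupling of a primary bromide with a primary Grignard reagent; the first equivalent of 2 only deprotonates the alcohol, whose alkoxide is inert.

Step 2
Reactants: 5 13-phenyltridecan-1-ol
Product: 7 13-phenyltridecanal oxime (E/Z mixture), via 13-phenyltridecanal 6 (not isolated)
Conditions: TEMPO (10 mol %), PhI(OAc)2 (1.1 equiv), CH2Cl2, rt; then NH2OH·HCl (2 equiv), pyridine, EtOH, rt
Reagents that add atoms: hydroxylamine hydrochloride, NO.Cl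
Why: the oxoammonium (TEMPO) oxidation stops at the aldehyde, which condenses with hydroxylamine to the aldoxime; excess hydroxylamine also destroys residual oxidant and the oxime geometry is irrelevant.

Step 3
Reactants: 8 (S)-5-oxotetrahydrofuran-2-carboxylic acid
Product: 11 (S)-2-hydroxy-5-oxohexanoic acid (in equilibrium with its cyclic hemiketal; used crude), via lithium (S)-5-oxotetrahydrofuran-2-carboxylate 9 (not isolated), via dilithium lactolate 10 (not isolated)
Conditions: MeLi (2.05 equiv), THF, −78 °C; then HCl/Et2O (2.1 equiv), −78 °C → rt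
Reagents that add atoms: methyllithium, [Li]C
Why: nucleophilic mono-addition to a lactone: the lithium carboxylate is inert at −78 °C, the lactone takes up one MeLi and the lactolate survives until the quench; the stereocentre is not touched.

Step 4
Reactants: 11 (S)-2-hydroxy-5-oxohexanoic acid
Product: 12 methyl (S)-2-hydroxy-5-oxohexanoate
Conditions: TMSCHN2, toluene/MeOH (4:1), 0 °C
Reagents that add atoms: (trimethylsilyl)diazomethane, C[Si](C)(C)C=[N+]=[N-]
Why: diazoalkane O-methylation of the carboxylic acid under neutral conditions, so the α-hydroxy stereocentre and the ketone are left alone.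

Step 5
Reactants: 12 methyl (S)-2-hydroxy-5-oxohexanoate
Product: 13 methyl (S)-2-((tert-butyldimethylsilyl)oxy)-5-oxohexanoate
Conditions: TBSCl, imidazole, DMF, rt
Reagents that add atoms: tert-butyldimethylsilyl chloride, CC(C)(C)[Si](C)(C)Cl
Why: imidazole-mediated silylation of the secondary alcohol traps the open-chain tautomer and shields the α-hydrogen of the ester for the next step.

Step 6
Reactants: 13 methyl (S)-2-((tert-butyldimethylsilyl)oxy)-5-oxohexanoate
Product: 16 (S)-4-((tert-butyldimethylsilyl)oxy)cyclohexane-1,3-dione (largely enolised), via lithium methyl-ketone enolate 14 (not isolated), via lithium dionate 15 (not isolated)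
Conditions: LiN(SiMe3)2 (2.0 equiv), THF, −78 → 0 °C; then 1 M HCl to pH 3, 0 °C
Reagents that add atoms: none
Why: intramolecular Claisen (Dieckmann-type) condensation, a 6-(enolendo)-exo-trig attack of the kinetic methyl-ketone enolate on the ester; the product is held as its dionate, so the hindered α-silyloxy stereocentre is not enolised.

Step 7
Reactants: 7 13-phenyltridecanal oxime; 16 (S)-4-((tert-butyldimethylsilyl)oxy)cyclohexane-1,3-dione
Product: 20 (S)-5-((tert-butyldimethylsilyl)oxy)-3-(12-phenyldodecyl)-6,7-dihydrobenzo[d]isoxazol-4(5H)-one, via hydroximoyl chloride 17 (not isolated), via nitrile oxide 18 (not isolated), via 7a-hydroxyisoxazoline cycloadduct 19 (not isolated)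
Conditions: 7 (1.3 equiv), NCS (1.3 equiv), DMF, rt; then added slowly to 16, Et3N (2.5 equiv), CH2Cl2, 0 °C → rt
Reagents that add atoms: none
Why: Huisgen 1,3-dipolar cycloaddition of the nitrile oxide across the enol C=C of the dione (carbon to the nucleophilic C2, oxygen to the enol carbon remote from the bulky silyloxy group), then loss of water to the aromatic isoxazole; the stereocentre is a spectator, and the regioisomer with oxygen on the other carbonyl would give the same 21 in step 8.

Step 8
Reactants: 20 (S)-5-((tert-butyldimethylsilyl)oxy)-3-(12-phenyldodecyl)-6,7-dihydrobenzo[d]isoxazol-4(5H)-one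
Product: 23 oleiferinone, via enaminodione 21 (not isolated), via O-TBS-oleiferinone 22 (not isolated)
Conditions: H2 (1 atm), 10% Pd/C, EtOH, rt; filter; then 2 M HCl aq/THF, 50 °C
Reagents that add atoms: water, O
Why: hydrogenolysis of the weak isoxazole N–O bond gives the vinylogous amide, whose acid hydrolysis releases the β-triketone while the same acid cleaves the silyl ether; the carbinol carbon is not involved.

**Compound list**

1 | 11-bromoundecan-1-ol | OCCCCCCCCCCCBr | starting material
2 | 2-phenylethylmagnesium chloride | Cl[Mg]CCc1ccccc1 | starting material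
3 | chloromagnesium 11-bromoundecan-1-olate | BrCCCCCCCCCCCO[Mg]Cl | intermediate
4 | chloromagnesium 13-phenyltridecan-1-olate | Cl[Mg]OCCCCCCCCCCCCCc1ccccc1 | intermediate
5 | 13-phenyltridecan-1-ol | OCCCCCCCCCCCCCc1ccccc1 | intermediate
6 | 13-phenyltridecanal | O=CCCCCCCCCCCCCc1ccccc1 | intermediate
7 | 13-phenyltridecanal oxime (E/Z mixture) | ON=CCCCCCCCCCCCCc1ccccc1 | intermediate
8 | (S)-5-oxotetrahydrofuran-2-carboxylic acid | O=C1CC[C@H](O1)C(=O)O | starting material
9 | lithium (S)-5-oxotetrahydrofuran-2-carboxylate | O=C1CC[C@H](O1)C(=O)[O-].[Li+] | intermediate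
10 | dilithium (2S)-5-methyl-5-oxidotetrahydrofuran-2-carboxylate (lactolate, both C5 epimers) | CC1([O-])CC[C@H](O1)C(=O)[O-].[Li+].[Li+] | intermediate
11 | (S)-2-hydroxy-5-oxohexanoic acid | CC(=O)CC[C@H](O)C(=O)O | intermediate
12 | methyl (S)-2-hydroxy-5-oxohexanoate | CC(=O)CC[C@H](O)C(=O)OC | intermediate
13 | methyl (S)-2-((tert-butyldimethylsilyl)oxy)-5-oxohexanoate | CC(=O)CC[C@H](O[Si](C)(C)C(C)(C)C)C(=O)OC | intermediate
14 | lithium (S)-5-((tert-butyldimethylsilyl)oxy)-6-methoxy-6-oxohex-1-en-2-olate | C=C([O-])CC[C@H](O[Si](C)(C)C(C)(C)C)C(=O)OC.[Li+] | intermediate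
15 | lithium (S)-4-((tert-butyldimethylsilyl)oxy)-3-oxocyclohex-1-en-1-olate | [O-]C1=CC(=O)[C@@H](O[Si](C)(C)C(C)(C)C)CC1.[Li+] | intermediate
16 | (S)-4-((tert-butyldimethylsilyl)oxy)cyclohexane-1,3-dione | O=C1CC[C@H](O[Si](C)(C)C(C)(C)C)C(=O)C1 | intermediate
17 | N-hydroxy-13-phenyltridecanimidoyl chloride | ON=C(Cl)CCCCCCCCCCCCc1ccccc1 | intermediate
18 | 13-phenyltridecanenitrile oxide | [O-][N+]#CCCCCCCCCCCCCc1ccccc1 | intermediate
19 | (5S)-5-((tert-butyldimethylsilyl)oxy)-7a-hydroxy-3-(12-phenyldodecyl)-3a,6,7,7a-tetrahydrobenzo[d]isoxazol-4(5H)-one (cis-fused, both faces) | O=C1[C@@H](O[Si](C)(C)C(C)(C)C)CCC2(O)ON=C(CCCCCCCCCCCCc3ccccc3)C12 | intermediate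
20 | (S)-5-((tert-butyldimethylsilyl)oxy)-3-(12-phenyldodecyl)-6,7-dihydrobenzo[d]isoxazol-4(5H)-one | O=C1[C@@H](O[Si](C)(C)C(C)(C)C)CCc2onc(CCCCCCCCCCCCc3ccccc3)c12 | intermediate
21 | (S)-2-(1-amino-13-phenyltridecylidene)-4-((tert-butyldimethylsilyl)oxy)cyclohexane-1,3-dione | NC(CCCCCCCCCCCCc1ccccc1)=C1C(=O)CC[C@H](O[Si](C)(C)C(C)(C)C)C1=O | intermediate
22 | (S)-6-((tert-butyldimethylsilyl)oxy)-3-hydroxy-2-(13-phenyltridecanoyl)cyclohex-2-en-1-one | O=C(CCCCCCCCCCCCc1ccccc1)C1=C(O)CC[C@H](O[Si](C)(C)C(C)(C)C)C1=O | intermediate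
23 | oleiferinone, (S)-3,6-dihydroxy-2-(13-phenyltridecanoyl)cyclohex-2-en-1-one | O=C(CCCCCCCCCCCCc1ccccc1)C1=C(O)CC[C@H](O)C1=O | target

**Step count and weak points**

Total step count: 8. Longest linear sequence: 6 steps (8 to 23, steps 3 to 8).

Step 3 is the first weak point: MeLi may add twice to give the tertiary alcohol, or the carboxylate may be too insoluble to react cleanly. Fallback: starting from 8, the lactone is opened instead with the magnesium amide made from MeNHOMe·HCl and iPrMgCl (THF, −20 °C; the carboxylate is inert) to give (S)-2-hydroxy-5-[methoxy(methyl)amino]-5-oxopentanoic acid F1. MeMgBr (0 °C) is then added in the same flask. The chelated tetrahedral intermediate of the Weinreb amide cannot take up a second methyl group, and acid work-up comes back to the route at 11.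

Step 7 is the second weak point: the aliphatic nitrile oxide 18 may dimerise to the furoxan, or the free dione may be chlorinated or O-imidoylated. Fallback: starting from 16, condensation with pyrrolidine (toluene, 4 Å sieves, rt) gives the vinylogous amide (S)-6-((tert-butyldimethylsilyl)oxy)-3-(pyrrolidin-1-yl)cyclohex-2-en-1-one F2, a neutral and more electron-rich dipolarophile. Nitrile oxide 18, made from 7 as in step 7, adds across the enamine double bond to the aminal (5S)-5-((tert-butyldimethylsilyl)oxy)-3-(12-phenyldodecyl)-7a-(pyrrolidin-1-yl)-3a,6,7,7a-tetrahydrobenzo[d]isoxazol-4(5H)-one F3. F3 is not isolated and loses pyrrolidine to come back to the route at 20.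

Step 8 is the third weak point: hydrolysis of the doubly stabilised vinylogous amide 21 may need acid hot enough to erode the α-ketol stereocentre. Fallback: starting from 21, isolated after the hydrogenolysis stage, the nitrogen is acylated with Boc2O and DMAP (MeCN, rt) to give di-tert-butyl (S)-N-[1-(3-((tert-butyldimethylsilyl)oxy)-2,6-dioxocyclohexylidene)-13-phenyltridecyl]imidodicarbonate F4. With the nitrogen lone pair tied up, LiOH (THF/H2O, 0 °C) displaces the imidodicarbonate by addition–elimination, and acidification comes back to the route at 22. Compound 22 is then desilylated with HF·pyridine (MeCN, 0 °C) to 23.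

**Further compounds**

F1 | step 3 | (S)-2-hydroxy-5-[methoxy(methyl)amino]-5-oxopentanoic acid | CON(C)C(=O)CC[C@H](O)C(=O)O
F2 | step 7 | (S)-6-((tert-butyldimethylsilyl)oxy)-3-(pyrrolidin-1-yl)cyclohex-2-en-1-one | C1(N2CCCC2)=CC(=O)[C@@H](O[Si](C)(C)C(C)(C)C)CC1
F3 | step 7 | (5S)-5-((tert-butyldimethylsilyl)oxy)-3-(12-phenyldodecyl)-7a-(pyrrolidin-1-yl)-3a,6,7,7a-tetrahydrobenzo[d]isoxazol-4(5H)-one | O=C1[C@@H](O[Si](C)(C)C(C)(C)C)CCC2(N3CCCC3)ON=C(CCCCCCCCCCCCc4ccccc4)C12
F4 | step 8 | di-tert-butyl (S)-N-[1-(3-((tert-butyldimethylsilyl)oxy)-2,6-dioxocyclohexylidene)-13-phenyltridecyl]imidodicarbonate | CC(C)(C)OC(=O)N(C(=O)OC(C)(C)C)C(CCCCCCCCCCCCc1ccccc1)=C1C(=O)CC[C@H](O[Si](C)(C)C(C)(C)C)C1=O
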